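**Retrosynthetic overview**
1. The ten-membered ring is closed last at C8–C9: a carbene turns the C9 aldehyde into an acyl anion equivalent (Breslow intermediate) that attacks the C8 ketone of a preformed 3-hydroxy-3-methylfuran-2,4-dione. C9 is then reduced and acetylated, and the ring A cis-diol is added by OsO4 near the end.
2. The open-chain precursor comes from a Nozaki–Hiyama–Kishi coupling at C4–C5 between a (Z)-vinyl iodide lactone and a β-hydroxy-α-silyloxy aldehyde; C4 is then set by oxidation and 1,3-anti reduction.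
3. C2 and C3 come from an L-proline aldol of the ring A aldehyde with (tert-butyldimethylsilyloxy)acetaldehyde.
4. Ring A is formed first, by an enantioselective Diels–Alder reaction (sets C1 and C10), and its enone is converted to the 11,13-diene.
5. The γ-lactone is formed second, on a separate branch, from (R)-lactic acid (Seebach dioxolanone) and (S)-glyceraldehyde acetonide; the ten-membered ring is formed third.

Assumption: atoms carry briarane numbers (C1 and C10 ring fusion, C2–C9 around the ten-membered ring, C11–C14 ring A, C15/C16/C18/C20 the methyls on C1/C5/C17/C11, C19 the lactone carbonyl); in step 3 the TADDOL enantiomer that leads to the (1S,10S) enone is meant.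

**Route**

Step 1
Reactants: 1 (tert-butyldimethylsilyloxy)acetaldehyde; 2 2-(triphenylphosphoranylidene)propanal
Product: 3 (E)-4-(tert-butyldimethylsilyloxy)-2-methylbut-2-enal
Conditions: toluene, 80 °C
Reagents that add atoms: none
Why: Wittig olefination with a stabilised ylide gives the E enal, which places the C15 methyl and the C9 arm cis for the cycloaddition.

Step 2
Reactants: 4 (E)-1-(dimethylamino)pent-1-en-3-one
Product: 5 (1E,3Z)-3-(tert-butyldimethylsilyloxy)-N,N-dimethylpenta-1,3-dien-1-amine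
Conditions: TBSOTf, Et3N, Et2O, 0 °C
Reagents that add atoms: tert-butyldimethylsilyl trifluoromethanesulfonate, CC(C)(C)[Si](C)(C)OS(=O)(=O)C(F)(F)F
Why: Soft enolisation of the vinylogous amide (O-silylation, then deprotonation of the ethyl group) gives the 1-amino-3-siloxy diene with the methyl group on the outside.

Step 3
Reactants: 3 (E)-4-(tert-butyldimethylsilyloxy)-2-methylbut-2-enal; 5 (1E,3Z)-3-(tert-butyldimethylsilyloxy)-N,N-dimethylpenta-1,3-dien-1-amine
Product: 8 (4S,5S)-5-[(tert-butyldimethylsilyloxy)methyl]-4-(hydroxymethyl)-4,6-dimethylcyclohex-2-en-1-one (C6 epimers), via cycloadduct aldehyde 6 (not isolated), via amino alcohol 7 (not isolated)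
Conditions: 1-naphthyl-TADDOL (20 mol%, using the enantiomer that gives 8), toluene, −78 to −40 °C; LiAlH4, Et2O, −78 to 0 °C; 0.1 M HCl, THF, 0 °C
Reagents that add atoms: none
Why: Hydrogen-bond-catalysed Diels–Alder reaction of the aminosiloxydiene with the α-substituted enal joins C14–C1 and C11–C10 and sets C1 and C10 (methyl and C9 arm cis by suprafacial addition to the E enal, absolute sense from the TADDOL); hydride reduction of the aldehyde and acid-induced enol ether hydrolysis with β-elimination of dimethylamine then give the enone.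

Step 4
Reactants: 8 (4S,5S)-5-[(tert-butyldimethylsilyloxy)methyl]-4-(hydroxymethyl)-4,6-dimethylcyclohex-2-en-1-one
Product: 10 dienyl triflate (C12–OTf; C11=C12 and C13=C14; C1 and C10 as in 8), via dipotassium alkoxide enolate 9 (not isolated)
Conditions: KN(SiMe3)2 (2.2 equiv), THF, −78 °C; PhNTf2 (1.05 equiv), −78 to 0 °C
Reagents that add atoms: N-phenylbis(trifluoromethanesulfonimide), O=S(=O)(N(c1ccccc1)S(=O)(=O)C(F)(F)F)C(F)(F)F
Why: Enol triflate formation: the ketone can only be deprotonated at C11 because C1 is quaternary, and the dienolate oxygen is triflated in preference to the hindered neopentyl alkoxide.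

Step 5
Reactants: 10 dienyl triflate
Product: 11 [(1S,6S)-6-[(tert-butyldimethylsilyloxy)methyl]-1,5-dimethylcyclohexa-2,4-dien-1-yl]methanol
Conditions: Pd(OAc)2 (5 mol%), PPh3 (10 mol%), HCO2H, Bu3N, DMF, 60 °C
Reagents that add atoms: none
Why: Palladium-catalysed formate reduction of the vinyl triflate replaces OTf by H and leaves the conjugated 11,13-diene that later takes the cis-diol.

Step 6
Reactants: 11 [(1S,6S)-6-[(tert-butyldimethylsilyloxy)methyl]-1,5-dimethylcyclohexa-2,4-dien-1-yl]methanol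
Product: 12 (1S,6S)-6-[(tert-butyldimethylsilyloxy)methyl]-1,5-dimethylcyclohexa-2,4-diene-1-carbaldehyde
Conditions: Dess–Martin periodinane, NaHCO3, CH2Cl2, 0 °C to rt
Reagents that add atoms: none
Why: Dess–Martin oxidation gives the non-enolisable C2 aldehyde without touching the diene or a stereocentre.

Step 7
Reactants: 13 (R)-lactic acid; 14 pivalaldehyde
Product: 15 (2R,5R)-2-tert-butyl-5-methyl-1,3-dioxolan-4-one
Conditions: TsOH·H2O (cat.), H2SO4 (cat.), pentane, reflux, Dean–Stark; crystallisation of the cis isomer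
Reagents that add atoms: none
Why: Acid-catalysed acetalisation (Seebach dioxolanone) stores the lactic acid configuration in the acetal carbon for self-regeneration of the stereocentre.

Step 8
Reactants: 16 (R)-2,2-dimethyl-1,3-dioxolane-4-methanol
Product: 17 (S)-2,2-dimethyl-1,3-dioxolane-4-carbaldehyde
Conditions: TEMPO (10 mol%), PhI(OAc)2, CH2Cl2, rt; used crude
Reagents that add atoms: none
Why: Oxoammonium oxidation of the primary alcohol gives the aldehyde without touching the stereocentre that becomes C7.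

Step 9
Reactants: 15 (2R,5R)-2-tert-butyl-5-methyl-1,3-dioxolan-4-one; 17 (S)-2,2-dimethyl-1,3-dioxolane-4-carbaldehyde
Product: 19 (2R,5S)-2-tert-butyl-5-{hydroxy[(4S)-2,2-dimethyl-1,3-dioxolan-4-yl]methyl}-5-methyl-1,3-dioxolan-4-one (carbinol epimers), via lithium enolate 18 (not isolated)
Conditions: LiN(iPr)2, THF, −78 °C; then 17, −78 °C; NH4Cl
Reagents that add atoms: none
Why: Seebach aldol with self-regeneration of the stereocentre: the aldehyde adds to the enolate face opposite the tert-butyl group, which sets C17 (S) with net retention; the C8 carbinol epimers do not matter because C8 is oxidised in step 20.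

Step 10
Reactants: 19 (2R,5S)-2-tert-butyl-5-{hydroxy[(4S)-2,2-dimethyl-1,3-dioxolan-4-yl]methyl}-5-methyl-1,3-dioxolan-4-one
Product: 20 (3S,5S)-3,4-dihydroxy-5-(hydroxymethyl)-3-methyloxolan-2-one (C4 epimers)
Conditions: TFA–H2O (4:1), rt; toluene azeotrope
Reagents that add atoms: none
Why: Acid removes both acetals and the freed C7 hydroxyl closes the γ-lactone (favoured over the δ-lactone) with loss of pivalaldehyde.

Step 11
Reactants: 20 (3S,5S)-3,4-dihydroxy-5-(hydroxymethyl)-3-methyloxolan-2-one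
Product: 21 (3S,5S)-3-hydroxy-3-methyl-4-(triethylsilyloxy)-5-[(triethylsilyloxy)methyl]oxolan-2-one (C4 epimers)
Conditions: Et3SiCl (2.3 equiv), imidazole, DMF, 0 °C
Reagents that add atoms: chlorotriethylsilane, CC[Si](Cl)(CC)CC
Why: Silylation takes the primary and the secondary hydroxyl and leaves the hindered tertiary C17 hydroxyl free.

Step 12
Reactants: 21 (3S,5S)-3-hydroxy-3-methyl-4-(triethylsilyloxy)-5-[(triethylsilyloxy)methyl]oxolan-2-one
Product: 23 (2R,4S)-4-hydroxy-4-methyl-5-oxo-3-(triethylsilyloxy)oxolane-2-carbaldehyde (C3 epimers), via alkoxysulfonium salt 22 (not isolated)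
Conditions: (COCl)2, DMSO, CH2Cl2, −78 to −40 °C; Et3N, −78 °C to rt
Reagents that add atoms: none
Why: Under Swern conditions the chlorosulfonium salt cleaves only the primary triethylsilyl ether and the resulting alkoxysulfonium salt is oxidised directly to the C6 aldehyde, while the secondary silyl ether survives.

Step 13
Reactants: 23 (2R,4S)-4-hydroxy-4-methyl-5-oxo-3-(triethylsilyloxy)oxolane-2-carbaldehyde
Product: 24 (3S,5S)-3-hydroxy-5-[(Z)-2-iodoprop-1-en-1-yl]-3-methyl-4-(triethylsilyloxy)oxolan-2-one (C4 epimers)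
Conditions: EtPPh3I, n-BuLi, THF; I2, −78 °C; NaN(SiMe3)2, −20 °C; then 23, −78 °C
Reagents that add atoms: ethyltriphenylphosphonium iodide, CC[P+](c1ccccc1)(c1ccccc1)c1ccccc1.[I-]; iodine, II
Why: Stork–Zhao-type Wittig reaction with the α-iodo ylide gives the Z vinyl iodide (iodine cis to C7), which fixes the 5Z geometry because the later coupling goes with retention.

Step 14
Reactants: 12 (1S,6S)-6-[(tert-butyldimethylsilyloxy)methyl]-1,5-dimethylcyclohexa-2,4-diene-1-carbaldehyde; 1 (tert-butyldimethylsilyloxy)acetaldehyde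
Product: 25 (2S,3S)-2-(tert-butyldimethylsilyloxy)-3-hydroxy-3-{(1S,6S)-6-[(tert-butyldimethylsilyloxy)methyl]-1,5-dimethylcyclohexa-2,4-dien-1-yl}propanal
Conditions: L-proline (30 mol%), DMF, 4 °C, 1 added by syringe pump over 24 h
Reagents that add atoms: none
Why: Proline enamine aldol (Houk–List transition state) of the α-silyloxy aldehyde with the non-enolisable acceptor gives the anti adduct and sets C2 (S) and C3 under catalyst control; slow addition suppresses donor dimerisation.

Step 15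
Reactants: 25 (2S,3S)-aldol aldehyde; 24 (Z)-vinyl iodide lactone (1.5 equiv)
Product: 26 C4–C5 coupled allylic alcohol (2-OH and 3-OTBS as in 25; 4-OH as both epimers; 5Z; lactone with 8-OTES and 17-OH; ring A diene with 9-OTBS)
Conditions: CrCl2 (6 equiv), NiCl2 (2 mol%), DMSO, rt
Reagents that add atoms: none
Why: Nozaki–Hiyama–Kishi coupling forms C4–C5 with retention of the Z geometry and tolerates the lactone, the free hydroxyls and the diene; the C4 epimers are converged in steps 16 and 17.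

Step 16
Reactants: 26 C4–C5 coupled allylic alcohol
Product: 27 C4 ketone (Z enone; otherwise as 26)
Conditions: MnO2, CH2Cl2, rt
Reagents that add atoms: none
Why: MnO2 oxidises only the allylic C4 alcohol and leaves the non-allylic C2 hydroxyl, which is needed to direct the next step.

Step 17
Reactants: 27 C4 ketone
Product: 28 2,4-anti diol (C2, C3 and C4 as in the target; otherwise as 26)
Conditions: Me4NBH(OAc)3, MeCN–AcOH, −30 °C
Reagents that add atoms: none
Why: Evans–Saksena reduction delivers hydride intramolecularly from the boron bound to the C2 oxygen through a chair transition state, giving the 1,3-anti diol and so the 4S centre.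

Step 18
Reactants: 28 2,4-anti diol
Product: 29 2,4-diacetate (3-OTBS; 8-OTES; 9-OTBS; 17-OH free)
Conditions: Ac2O, pyridine, DMAP (0.1 equiv), CH2Cl2, 0 °C to rt
Reagents that add atoms: acetic anhydride, CC(=O)OC(C)=O
Why: DMAP-catalysed acetylation takes the two secondary hydroxyls, while the tertiary C17 hydroxyl does not react under these conditions.

Step 19
Reactants: 29 2,4-diacetate
Product: 30 8,9-diol (primary C9 hydroxyl and C8 carbinol free; 3-OTBS kept)
Conditions: HF·pyridine, pyridine, THF, 0 °C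
Reagents that add atoms: none
Why: Buffered HF cleaves the primary TBS ether and the secondary triethylsilyl ether much faster than the C3 TBS ether, which is flanked by two acetoxy-bearing carbons.

Step 20
Reactants: 30 8,9-diol
Product: 31 keto aldehyde (C9 aldehyde; C8 ketone of a 3-hydroxy-3-methylfuran-2,4-dione)
Conditions: Dess–Martin periodinane (3 equiv), NaHCO3, CH2Cl2, 0 °C to rt; used at once
Reagents that add atoms: none
Why: One Dess–Martin oxidation turns the primary alcohol into the C9 aldehyde and the C8 carbinol into the ketone under neutral conditions, which protect the acidic C7–H.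

Step 21
Reactants: 31 keto aldehyde
Product: 32 macrocyclic ketol (9-oxo; 8-OH; C8 as in the target; ten-membered ring closed)
Conditions: 2-(pentafluorophenyl)-6,7-dihydro-5H-pyrrolo[2,1-c][1,2,4]triazol-2-ium tetrafluoroborate (20 mol%), iPr2NEt (20 mol%), CH2Cl2 (0.002 M, slow addition of 31), 35 °C
Reagents that add atoms: none
Why: Proposed new method: the triazolylidene adds to the unhindered C9 aldehyde to give the Breslow intermediate (an acyl anion equivalent), whose carbon attacks the strongly activated C8 ketone on the face carrying H7 and the small hydroxyl (opposite the C6 chain and the C18 methyl), closing the ten-membered ring and setting C8 (R), with only catalytic weak base present to spare C7–H and C10–H; the closest known chemistry is the carbene-catalysed intramolecular crossed aldehyde–ketone benzoin reaction (five- and six-membered rings) and the carbene-catalysed macrocyclic Stetter reaction.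

Step 22
Reactants: 32 macrocyclic ketol
Product: 33 8,9-diol (9S carbinol; otherwise as 32)
Conditions: Zn(BH4)2, Et2O, −20 °C
Reagents that add atoms: none
Why: Chelation-controlled reduction: zinc bridges the C8 hydroxyl and the C9 carbonyl and hydride enters from the side of C7, away from the quaternary C17, which gives the 9S alcohol.

Step 23
Reactants: 33 8,9-diol
Product: 34 2,4,9-triacetate (3-OTBS; 11,13-diene; tertiary 8-OH and 17-OH free)
Conditions: Ac2O, pyridine, DMAP (0.1 equiv), CH2Cl2, rt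
Reagents that add atoms: acetic anhydride, CC(=O)OC(C)=O
Why: Acetylation takes the only free secondary hydroxyl (C9) and leaves the two tertiary ones.

Step 24
Reactants: 34 2,4,9-triacetate
Product: 35 3-O-(tert-butyldimethylsilyl) derivative of the target
Conditions: OsO4 (5 mol%), NMO (1.1 equiv), acetone–H2O, 0 °C
Reagents that add atoms: osmium tetroxide, O=[Os](=O)(=O)=O; N-methylmorpholine N-oxide, C[N+]1([O-])CCOCC1; water, O
Why: Upjohn dihydroxylation attacks the most electron-rich trisubstituted C11=C12 bond of the diene from the face opposite the C9 substituent on C10, giving the cis 11S,12R diol; the C5=C6 bond is deactivated by its two allylic acyloxy groups and C13=C14 is shielded by the quaternary C1.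

Step 25
Reactants: 35 3-O-(tert-butyldimethylsilyl) derivative of the target
Product: 36 target
Conditions: HF·pyridine, THF, 0 °C to rt
Reagents that add atoms: none
Why: Desilylation under mildly acidic fluoride conditions frees the C3 hydroxyl without acetyl migration from C2 or C4.

**Compound list**

1 | (tert-butyldimethylsilyloxy)acetaldehyde | O=CCO[Si](C)(C)C(C)(C)C | starting material
2 | 2-(triphenylphosphoranylidene)propanal | CC(C=O)=P(c1ccccc1)(c1ccccc1)c1ccccc1 | starting material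
3 | (E)-4-(tert-butyldimethylsilyloxy)-2-methylbut-2-enal | O=C/C(C)=C/CO[Si](C)(C)C(C)(C)C | intermediate
4 | (E)-1-(dimethylamino)pent-1-en-3-one | CCC(=O)/C=C/N(C)C | starting material
5 | (1E,3Z)-3-(tert-butyldimethylsilyloxy)-N,N-dimethylpenta-1,3-dien-1-amine | C/C=C(O[Si](C)(C)C(C)(C)C)/C=C/N(C)C | intermediate
6 | Diels–Alder adduct: 2-(dimethylamino)-4-silyloxycyclohex-3-ene-1-carbaldehyde, C1 and C10 as in 8, amine- and methyl-bearing ring carbons unassigned | O=C[C@@]1(C)C(N(C)C)C=C(O[Si](C)(C)C(C)(C)C)C(C)[C@@H]1CO[Si](C)(C)C(C)(C)C | intermediate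
7 | amino alcohol from reduction of 6 | OC[C@@]1(C)C(N(C)C)C=C(O[Si](C)(C)C(C)(C)C)C(C)[C@@H]1CO[Si](C)(C)C(C)(C)C | intermediate
8 | (4S,5S)-5-[(tert-butyldimethylsilyloxy)methyl]-4-(hydroxymethyl)-4,6-dimethylcyclohex-2-en-1-one (C6 epimers) | OC[C@@]1(C)C=CC(=O)C(C)[C@@H]1CO[Si](C)(C)C(C)(C)C | intermediate
9 | dipotassium alkoxide dienolate of 8 | [K+].[K+].[O-]C[C@@]1(C)C=CC([O-])=C(C)[C@@H]1CO[Si](C)(C)C(C)(C)C | intermediate
10 | dienyl triflate of 8 (C12–OTf, 11,13-diene) | OC[C@@]1(C)C=CC(OS(=O)(=O)C(F)(F)F)=C(C)[C@@H]1CO[Si](C)(C)C(C)(C)C | intermediate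
11 | [(1S,6S)-6-[(tert-butyldimethylsilyloxy)methyl]-1,5-dimethylcyclohexa-2,4-dien-1-yl]methanol | OC[C@@]1(C)C=CC=C(C)[C@@H]1CO[Si](C)(C)C(C)(C)C | intermediate
12 | (1S,6S)-6-[(tert-butyldimethylsilyloxy)methyl]-1,5-dimethylcyclohexa-2,4-diene-1-carbaldehyde | O=C[C@@]1(C)C=CC=C(C)[C@@H]1CO[Si](C)(C)C(C)(C)C | intermediate
13 | (R)-lactic acid | C[C@@H](O)C(=O)O | starting material
14 | pivalaldehyde | CC(C)(C)C=O | starting material
15 | (2R,5R)-2-tert-butyl-5-methyl-1,3-dioxolan-4-one | C[C@H]1O[C@@H](C(C)(C)C)OC1=O | intermediate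
16 | (R)-2,2-dimethyl-1,3-dioxolane-4-methanol | OC[C@@H]1COC(C)(C)O1 | starting material
17 | (S)-2,2-dimethyl-1,3-dioxolane-4-carbaldehyde | O=C[C@@H]1COC(C)(C)O1 | intermediate
18 | lithium enolate of 15 | CC1=C([O-])O[C@H](C(C)(C)C)O1.[Li+] | intermediate
19 | (2R,5S)-2-tert-butyl-5-{hydroxy[(4S)-2,2-dimethyl-1,3-dioxolan-4-yl]methyl}-5-methyl-1,3-dioxolan-4-one (carbinol epimers) | CC1(C)OC[C@H](O1)C(O)[C@]2(C)O[C@@H](C(C)(C)C)OC2=O | intermediate
20 | (3S,5S)-3,4-dihydroxy-5-(hydroxymethyl)-3-methyloxolan-2-one (C4 epimers) | OC[C@@H]1OC(=O)[C@@](C)(O)C1O | intermediate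
21 | (3S,5S)-3-hydroxy-3-methyl-4-(triethylsilyloxy)-5-[(triethylsilyloxy)methyl]oxolan-2-one (C4 epimers) | CC[Si](CC)(CC)OC[C@@H]1OC(=O)[C@@](C)(O)C1O[Si](CC)(CC)CC | intermediate
22 | alkoxydimethylsulfonium chloride from the primary ether of 21 | C[S+](C)OC[C@@H]1OC(=O)[C@@](C)(O)C1O[Si](CC)(CC)CC.[Cl-] | intermediate
23 | (2R,4S)-4-hydroxy-4-methyl-5-oxo-3-(triethylsilyloxy)oxolane-2-carbaldehyde (C3 epimers) | O=C[C@@H]1OC(=O)[C@@](C)(O)C1O[Si](CC)(CC)CC | intermediate
24 | (3S,5S)-3-hydroxy-5-[(Z)-2-iodoprop-1-en-1-yl]-3-methyl-4-(triethylsilyloxy)oxolan-2-one (C4 epimers) | I/C(C)=C\[C@@H]1OC(=O)[C@@](C)(O)C1O[Si](CC)(CC)CC | intermediate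
25 | (2S,3S)-2-(tert-butyldimethylsilyloxy)-3-hydroxy-3-{(1S,6S)-6-[(tert-butyldimethylsilyloxy)methyl]-1,5-dimethylcyclohexa-2,4-dien-1-yl}propanal | O=C[C@@H](O[Si](C)(C)C(C)(C)C)[C@@H](O)[C@@]1(C)C=CC=C(C)[C@@H]1CO[Si](C)(C)C(C)(C)C | intermediate
26 | C4–C5 coupled allylic alcohol (C4 and C8 epimers; 5Z) | O[C@@H]([C@@]1(C)C=CC=C(C)[C@@H]1CO[Si](C)(C)C(C)(C)C)[C@H](O[Si](C)(C)C(C)(C)C)C(O)/C(C)=C\[C@@H]1OC(=O)[C@@](C)(O)C1O[Si](CC)(CC)CC | intermediate
27 | C4 ketone (Z enone; C8 epimers) | O[C@@H]([C@@]1(C)C=CC=C(C)[C@@H]1CO[Si](C)(C)C(C)(C)C)[C@H](O[Si](C)(C)C(C)(C)C)C(=O)/C(C)=C\[C@@H]1OC(=O)[C@@](C)(O)C1O[Si](CC)(CC)CC | intermediate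
28 | 2,4-anti diol (C2, C3, C4 as in the target; C8 epimers) | O[C@@H]([C@@]1(C)C=CC=C(C)[C@@H]1CO[Si](C)(C)C(C)(C)C)[C@H](O[Si](C)(C)C(C)(C)C)[C@@H](O)/C(C)=C\[C@@H]1OC(=O)[C@@](C)(O)C1O[Si](CC)(CC)CC | intermediate
29 | 2,4-diacetate (C8 epimers) | CC(=O)O[C@@H]([C@@]1(C)C=CC=C(C)[C@@H]1CO[Si](C)(C)C(C)(C)C)[C@H](O[Si](C)(C)C(C)(C)C)[C@@H](OC(C)=O)/C(C)=C\[C@@H]1OC(=O)[C@@](C)(O)C1O[Si](CC)(CC)CC | intermediate
30 | 8,9-diol of the 2,4-diacetate (C8 epimers) | CC(=O)O[C@@H]([C@@]1(C)C=CC=C(C)[C@@H]1CO)[C@H](O[Si](C)(C)C(C)(C)C)[C@@H](OC(C)=O)/C(C)=C\[C@@H]1OC(=O)[C@@](C)(O)C1O | intermediate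
31 | keto aldehyde (C9 aldehyde, C8 ketone) | CC(=O)O[C@@H]([C@@]1(C)C=CC=C(C)[C@@H]1C=O)[C@H](O[Si](C)(C)C(C)(C)C)[C@@H](OC(C)=O)/C(C)=C\[C@@H]1OC(=O)[C@@](C)(O)C1=O | intermediate
32 | macrocyclic ketol (9-oxo, 8-hydroxy; 2,4-diacetate; 3-OTBS; 11,13-diene) | CC(=O)O[C@@H]1[C@H](O[Si](C)(C)C(C)(C)C)[C@@H](OC(C)=O)/C(C)=C\[C@@H]2OC(=O)[C@@](C)(O)[C@@]2(O)C(=O)[C@H]2C(C)=CC=C[C@]12C | intermediate
33 | macrocyclic 8,9-diol (9S) | CC(=O)O[C@@H]1[C@H](O[Si](C)(C)C(C)(C)C)[C@@H](OC(C)=O)/C(C)=C\[C@@H]2OC(=O)[C@@](C)(O)[C@@]2(O)[C@@H](O)[C@H]2C(C)=CC=C[C@]12C | intermediate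
34 | 2,4,9-triacetate with 3-OTBS and 11,13-diene | CC(=O)O[C@@H]1[C@H](O[Si](C)(C)C(C)(C)C)[C@@H](OC(C)=O)/C(C)=C\[C@@H]2OC(=O)[C@@](C)(O)[C@@]2(O)[C@@H](OC(C)=O)[C@H]2C(C)=CC=C[C@]12C | intermediate
35 | 3-O-(tert-butyldimethylsilyl) derivative of the target | CC(=O)O[C@@H]1[C@H](O[Si](C)(C)C(C)(C)C)[C@@H](OC(C)=O)/C(C)=C\[C@@H]2OC(=O)[C@@](C)(O)[C@@]2(O)[C@@H](OC(C)=O)[C@H]2[C@](C)(O)[C@H](O)C=C[C@]12C | intermediate
36 | target (1S,2S,3R,4S,5Z,7S,8S,9S,10S,11S,12R,17S) | CC(=O)O[C@@H]1[C@H](O)[C@@H](OC(C)=O)/C(C)=C\[C@@H]2OC(=O)[C@@](C)(O)[C@@]2(O)[C@@H](OC(C)=O)[C@H]2[C@](C)(O)[C@H](O)C=C[C@]12C | target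

**Step count and risk**

Total steps: 25. Longest linear sequence: 17 (steps 1, 3–6, 14–25; the lactone branch through steps 7, 9–13, 15–25 is equally long).

Three steps most likely to fail:

(a) Step 21, the ring-closing benzoin. The ten-membered ring may not close, the benzoin may revert, or C7 or C10 may epimerise. The fallback sets out from 11 and 24 and comes back at 34: the same C8–C9 bond is made between the fragments and the ring is closed at C4–C5 instead. HF·pyridine frees diene diol F1 from 11 and Dess–Martin periodinane gives dialdehyde F2. HF·pyridine on 24 gives lactone diol F3 and Dess–Martin periodinane gives furandione F4. The same triazolium salt with iPr2NEt joins F2 to F4 to give ketol aldehyde F5; only the unhindered C9 aldehyde of F2 forms a Breslow intermediate. L-Proline aldol with 1 gives hydroxy aldehyde F6. CrCl2/NiCl2 at high dilution closes the ring to macrocyclic allylic alcohol F7, and MnO2 gives enone F8. Me4NBH(OAc)3 reduces both hydroxyl-directed ketones (C4 and C9) to triol F9, and Ac2O/pyridine/DMAP gives 34.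

(b) Step 14, the proline cross-aldol. The neopentyl acceptor is hindered and the donor can dimerise.

(c) Step 3, the enantioselective cycloaddition. The β-substituted enal may react slowly or with low enantioselectivity. The fallback sets out from 3 and 5 and comes back at 8. The uncatalysed cycloaddition (toluene, rt), followed by the same LiAlH4 and HCl treatment, gives 8 together with its mirror-image enone alcohol F10. Esterification with (S)-2-methoxy-2-phenylacetic acid (DCC, DMAP) gives mandelate ester F11 from 8 and diastereomeric mandelate ester F12 from F10, which are separated on silica. K2CO3 in MeOH cleaves F11 back to 8.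

Further compounds
F1 | step 21 | diene diol [(1,5-dimethylcyclohexa-2,4-diene-1,6-diyl)dimethanol, C1 and C10 as in 11] | OC[C@@]1(C)C=CC=C(C)[C@@H]1CO
F2 | step 21 | dialdehyde (C2 and C9 aldehydes on the ring A diene) | O=C[C@@]1(C)C=CC=C(C)[C@@H]1C=O
F3 | step 21 | lactone diol (24 without the triethylsilyl group; C4 epimers) | I/C(C)=C\[C@@H]1OC(=O)[C@@](C)(O)C1O
F4 | step 21 | furandione (3S,5S)-3-hydroxy-5-[(Z)-2-iodoprop-1-en-1-yl]-3-methyloxolane-2,4-dione | I/C(C)=C\[C@@H]1OC(=O)[C@@](C)(O)C1=O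
F5 | step 21 | ketol aldehyde (C8–C9 joined; 9-oxo, 8-hydroxy; C2 aldehyde; vinyl iodide) | I/C(C)=C\[C@@H]1OC(=O)[C@@](C)(O)[C@@]1(O)C(=O)[C@H]1C(C)=CC=C[C@]1(C)C=O
F6 | step 21 | hydroxy aldehyde (2-OH, 3-OTBS, C4 aldehyde; 9-oxo; vinyl iodide) | I/C(C)=C\[C@@H]1OC(=O)[C@@](C)(O)[C@@]1(O)C(=O)[C@H]1C(C)=CC=C[C@]1(C)[C@H](O)[C@H](O[Si](C)(C)C(C)(C)C)C=O
F7 | step 21 | macrocyclic allylic alcohol (2-OH, 3-OTBS, 4-OH as both epimers, 9-oxo) | O[C@@H]1[C@H](O[Si](C)(C)C(C)(C)C)C(O)/C(C)=C\[C@@H]2OC(=O)[C@@](C)(O)[C@@]2(O)C(=O)[C@H]2C(C)=CC=C[C@]12C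
F8 | step 21 | macrocyclic enone (4,9-dioxo, 2-OH, 3-OTBS) | O[C@@H]1[C@H](O[Si](C)(C)C(C)(C)C)C(=O)/C(C)=C\[C@@H]2OC(=O)[C@@](C)(O)[C@@]2(O)C(=O)[C@H]2C(C)=CC=C[C@]12C
F9 | step 21 | macrocyclic triol (2-, 4- and 9-OH as in the target, 3-OTBS, 11,13-diene) | O[C@@H]1[C@H](O[Si](C)(C)C(C)(C)C)[C@@H](O)/C(C)=C\[C@@H]2OC(=O)[C@@](C)(O)[C@@]2(O)[C@@H](O)[C@H]2C(C)=CC=C[C@]12C
F10 | step 3 | mirror-image enone alcohol (enantiomer of 8) | OC[C@]1(C)C=CC(=O)C(C)[C@H]1CO[Si](C)(C)C(C)(C)C
F11 | step 3 | mandelate ester of 8 [(S)-2-methoxy-2-phenylacetate] | CO[C@H](C(=O)OC[C@@]1(C)C=CC(=O)C(C)[C@@H]1CO[Si](C)(C)C(C)(C)C)c1ccccc1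
F12 | step 3 | mandelate ester of F10 [(S)-2-methoxy-2-phenylacetate] | CO[C@H](C(=O)OC[C@]1(C)C=CC(=O)C(C)[C@H]1CO[Si](C)(C)C(C)(C)C)c1ccccc1
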